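**Remark on the chemistry:** the bromine is charged as one equivalent of crystalline tetrabutylammonium tribromide, whose anion holds one bromine at the electrophilic level and two as bromide. Raising these two bromides to the hypobromite level with peroxide uses two protons and the first substitution releases one, so the net demand is one proton per molecule of product, supplied by a KH2PO4/H3PO4 buffer. Acetonitrile is the co-solvent instead of an alcohol, so that the solvent can neither etherify the hydroxymethyl group nor drain the oxidant.

## Analysis of the target

Thelephenol 8 is an unsymmetrical diarylmethane, two phenol rings joined through one methylene carbon; it has no stereocentre and no ring that has to be built. Ring A is numbered from its phenolic carbon (OH at C1, Br at C2, hydroxymethyl at C4, the bridging benzyl carbon at C6), and ring B from the carbon that carries the bridge (C1, with Br at C3 and C5 and OH at C4). The sensitive groups are the 4-hydroxybenzyl alcohol unit of ring A, the doubly benzylic methylene and three aryl C–Br bonds. The first ionises towards a quinone methide under acid, heat or strong base and can be expelled by ipso substitution; the C–Br bonds would not survive zerovalent palladium, organometallic reagents or forcing hydride conditions. The difficulty is therefore one of timing and selectivity, not of skeleton: the Ar–CH2 bond and the alcohol oxidation level must be set without harm to C–Br bonds, and three bromines must land on three particular carbons out of seven aromatic C–H positions. The feature on which the plan rests is that both carbons para to a phenolic oxygen are already carbon-substituted (C4 of ring A by the hydroxymethyl group, C1 of ring B by the bridge), and that one ortho carbon of ring A (C6) carries the bridge as well. The three bromines therefore occupy exactly the three ortho C–H positions that the two phenols possess, C2 of ring A and C3 and C5 of ring B, while the four remaining C–H positions are meta to oxygen and unactivated. The halogen pattern of 8 is thus the innate electrophilic substitution pattern of the bromine-free bisphenol, which is also how a haloperoxidase would be expected to make it.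

## Retrosynthetic reasoning

**Three C–Br bonds (8 to 6 and 7).** All three carbon–bromine bonds are cut at once, which leads back to the bromine-free bisphenol 6 and the tribromide salt 7 as the halogen source. These bonds are cut first because they are the only bonds in 8 that are incompatible with cross-coupling and hydride chemistry, and because the substrate itself dictates where they form. What is gained is an end game with nothing after it and a precursor that carries no halogen. The forward reaction has to deliver all three bromine atoms of 7 as electrophiles to C2 of ring A and to C3 and C5 of ring B: one directly, and two after the released bromide has been re-oxidised by a peroxide under catalysis by pentavalent vanadium. It must do so faster than ipso attack at C4 or C6 of ring A or at C1 of ring B, and without oxidising the benzylic alcohol.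

**Oxidation level of the C4 side chain (6 to 5).** The hydroxymethyl group of 6 is traced back to the methyl ester of 5. An ester is chosen because it survives both an organozinc coupling and Lewis-acid ether cleavage, whereas a benzylic alcohol para to an oxygen substituent would be turned into a benzylic halide by the ether cleavage. The forward reaction is an aluminium hydride reduction that must tolerate two free phenols and stop at the alcohol.

**Two O–CH3 bonds (5 to 4).** The phenols of 5 are masked as the methyl ethers of 4. This is the form in which both aromatic building blocks are sold, and free phenols would protonate the benzylic zinc reagent. The forward reaction must cleave two aryl methyl ethers and spare the methyl ester.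

**The C6–CH2 bond (4 to 2 and 3, and 3 to 1).** The bond between C6 of ring A and the bridging methylene is cut, giving aryl bromide 2 and benzylic zinc chloride 3, which comes from benzylic chloride 1 by insertion of zinc into the C–Cl bond. The cut is made on this side of the methylene and with this polarity because 1 and 2 are both catalogue compounds, and because a benzylic zinc reagent is mild enough to leave the ester of 2 alone. The opposite cut would require a ring A benzylic metal that carries an ester and has to be made. An acid-mediated union of two phenol units was not considered further, since it gives ortho/para mixtures and oligomers. The forward reaction is a palladium-catalysed coupling between an sp3 zinc reagent and an aryl bromide flanked by a methoxy group.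

## Alternatives that were turned down

**Alternative 1:** The disconnection removes both bonds of the bridging carbon, which would enter as carbon monoxide A4 between a ring A aryl iodide, methyl 3-bromo-5-iodo-4-methoxybenzoate A2, and a ring B boronic acid, (3,5-dibromo-4-methoxyphenyl)boronic acid A3. The forward key step is a carbonylative Suzuki–Miyaura coupling under palladium catalysis with a carbonate base, giving the diaryl ketone A1, methyl 3-bromo-5-(3,5-dibromo-4-methoxybenzoyl)-4-methoxybenzoate.
- For: it is convergent, and every bromine is placed by the building blocks, so no selectivity question arises at the end and no free 4-hydroxybenzyl alcohol ever meets an electrophile. On that point it is stronger than the chosen plan.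
- Against: the catalyst must select the one C–I bond of A2 in the presence of three C–Br bonds in A2 and A3, and direct biaryl coupling without carbonyl insertion competes. A1 still needs deoxygenation of a diaryl ketone to the methylene, cleavage of two methyl ethers (one flanked by two bromines) and reduction of the ester beside three C–Br bonds. A2 and A3 must also be made.
- Comparison: the sequence is roughly twice as long. The chosen plan gives up placement by construction, and in exchange completes all palladium and hydride chemistry before any halogen is present and ends at the key step.

**Alternative 2:** The disconnection cuts the C1–C2 and C1–C6 bonds of ring B, so that ring B is made and not bought. Five of its carbons, both bromines and the oxygen come from 3,5-dibromo-4H-pyran-4-one A6; C1 with the bridge comes from the ylide carbon of a ring A 2-arylethylphosphonium salt A7. In the forward key step, A6 is O-silylated to a 4-silyloxypyrylium ion, the ylide of A7 adds at C2, the 2H-pyran opens to a dienal, and a second deprotonation triggers an intramolecular Wittig closure. The product is the tris(tert-butyldimethylsilyl) ether A5 of 8, which one desilylation would convert into 8.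
- For: the bromines and the oxygen of ring B are placed with certainty, only one step follows the key step, and no electrophilic bromination is run beside a free hydroxymethylphenol. On regiochemical certainty for ring B it is stronger.
- Against: A7 would still need its own bromination at C2 of ring A, two silyl protections and a two-carbon homologation to the phosphonium salt. The cascade has several branch points: the ylide may act as a base or attack silicon, it must add next to a bromine-bearing carbon, the dienal must hold a cis geometry to close, and the Wittig closure forms a fully substituted ring carbon.
- Comparison: it constructs a benzene ring that is available ready-made. The chosen plan joins two catalogue arenes in one coupling, and relies on blocked positions where this alternative relies on construction.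

**Alternative 3:** The disconnection cuts the C1–C6 and C4–C5 bonds of ring A, which would be assembled from methyl 3-hydroxy-2-oxo-2H-pyran-6-carboxylate A9 and a ring B ynone, 1-(3,5-dibromo-4-methoxyphenyl)prop-2-yn-1-one A10. The forward key step is an amine-promoted cycloaddition of the hydroxypyrone across the alkyne, followed by decarboxylative collapse of the bridged lactone to the phenol A8, methyl 3-(3,5-dibromo-4-methoxybenzoyl)-4-hydroxybenzoate.
- For: the polarity match of the two partners fixes the ring A pattern (OH at C1, acyl at C6, ester at C4), the ring B bromines arrive in place, and A9 derives from a renewable sugar acid.
- Against: A8 lacks the bromine at C2 of ring A, so a late electrophilic bromination is needed all the same. It also carries a bridging carbonyl that must be reduced to the methylene, and it needs a demethylation next to two bromines and an ester reduction in the presence of C–Br bonds. A10 is a reactive acceptor that the amine can attack, and it must first be prepared.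
- Comparison: it is several steps longer and does not avoid the selectivity issue of the chosen plan, only reduces it to one bromine. The chosen plan buys both rings and takes all three bromines in one operation.

Key step: step 4

## Route

**Step 1**
Reactants: 1 4-methoxybenzyl chloride; 2 methyl 3-bromo-4-methoxybenzoate
Product: 4 methyl 4-methoxy-3-(4-methoxybenzyl)benzoate, via 4-methoxybenzylzinc chloride 3 (not isolated)
Conditions: 1 (1.3 equiv), activated Zn dust, LiCl, THF, 25 °C; then 2, Pd(OAc)2 (2 mol %), 2-dicyclohexylphosphino-2′,6′-dimethoxybiphenyl (SPhos, 4 mol %), THF, 25→50 °C
Reagents that add atoms: none
Why: LiCl-assisted insertion of zinc into the benzylic C–Cl bond gives 3, which tolerates the ester of 2; Negishi coupling then proceeds by oxidative addition of zerovalent palladium into the C–Br bond, transmetalation and reductive elimination. The electron-rich, bulky phosphine speeds oxidative addition next to the methoxy group and suppresses benzylic homocoupling.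

**Step 2**
Reactants: 4 methyl 4-methoxy-3-(4-methoxybenzyl)benzoate
Product: 5 methyl 4-hydroxy-3-(4-hydroxybenzyl)benzoate
Conditions: BBr3 (3.5 equiv), CH2Cl2, −78→0 °C; then H2O, 0 °C
Reagents that add atoms: none
Why: Lewis-acid ether cleavage: BBr3 binds each ether oxygen and bromide attacks the methyl group in an SN2 step, and hydrolysis frees the phenols. The less basic ester oxygen reacts much more slowly at or below 0 °C, and the cleavage is placed before the reduction because a benzylic alcohol would be converted into a benzylic bromide.

**Step 3**
Reactants: 5 methyl 4-hydroxy-3-(4-hydroxybenzyl)benzoate
Product: 6 2-(4-hydroxybenzyl)-4-(hydroxymethyl)phenol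
Conditions: LiAlH4 (3 equiv), THF, 0 °C→rt; aq. potassium sodium tartrate, pH 6–7
Reagents that add atoms: none
Why: Hydride reduction of an aryl ester to the primary alcohol; the two phenols are first deprotonated by excess hydride, and the resulting phenoxide slows but does not stop the reduction at room temperature. A near-neutral tartrate work-up avoids acid-induced ionisation of the 4-hydroxybenzyl alcohol.

**Step 4**
Reactants: 6 2-(4-hydroxybenzyl)-4-(hydroxymethyl)phenol; 7 tetrabutylammonium tribromide (1.0 equiv)
Product: 8 thelephenol [2-bromo-6-(3,5-dibromo-4-hydroxybenzyl)-4-(hydroxymethyl)phenol]
Conditions: 7 (1.0 equiv, added in portions), KH2PO4/H3PO4 buffer (pH about 3, excess), MeCN/H2O, 0–5 °C; then NH4VO3 (5 mol %), 30% aq. H2O2 (2.0–2.1 equiv, slow addition), 0–5 °C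
Reagents that add atoms: none
Why: The tribromide of 7, in equilibrium with Br2 and bromide, brominates the first phenol ortho position directly; NH4VO3 and H2O2 then form the peroxo complex VO(O2)+ of pentavalent vanadium, which oxidises each bromide that has been set free by two electrons to hypobromous acid and is regenerated by further peroxide, so that all three bromine atoms of 7 end up as electrophiles. Each phenol undergoes electrophilic aromatic substitution ortho to its OH through an arenium ion that loses a proton; three such events, at C2 of ring A and at C3 and C5 of ring B, should give 8, with ring B expected to react first because it offers two free ortho positions. The closest known reaction type is the oxidative bromination of phenols with bromide and H2O2 under NH4VO3 or V2O5 catalysis, a functional model of vanadium bromoperoxidase, together with the bromination of phenols by quaternary ammonium tribromides and the exhaustive ortho-bromination of para-substituted phenols. No ring is closed and no stereocentre is formed. The selectivity required is ortho C–H substitution in preference to ipso attack at C4 and C6 of ring A and at C1 of ring B, to alcohol oxidation and to a fourth bromination. The substrate secures the first of these through its blocked para positions, which leave exactly three activated C–H sites, the meta positions being far less reactive. The procedure secures the rest: one equivalent of 7 fixes the bromine inventory at three atoms per molecule of 6, the peroxide is added slowly in the cold so that the electrophile never accumulates, bromide remains present until the last substitution so that the peroxo complex is intercepted before it can oxidise the benzylic alcohol, and the buffer supplies the one proton consumed overall without ionising the hydroxymethyl group.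

## Compound list

1 | 4-methoxybenzyl chloride | COc1ccc(CCl)cc1 | starting material
2 | methyl 3-bromo-4-methoxybenzoate | COC(=O)c1ccc(OC)c(Br)c1 | starting material
3 | 4-methoxybenzylzinc chloride (THF solution, LiCl complex) | COc1ccc(C[Zn]Cl)cc1 | intermediate
4 | methyl 4-methoxy-3-(4-methoxybenzyl)benzoate | COC(=O)c1ccc(OC)c(Cc2ccc(OC)cc2)c1 | intermediate
5 | methyl 4-hydroxy-3-(4-hydroxybenzyl)benzoate | COC(=O)c1ccc(O)c(Cc2ccc(O)cc2)c1 | intermediate
6 | 2-(4-hydroxybenzyl)-4-(hydroxymethyl)phenol | OCc1ccc(O)c(Cc2ccc(O)cc2)c1 | intermediate
7 | tetrabutylammonium tribromide (tribromide anion drawn as bromide plus dibromine) | CCCC[N+](CCCC)(CCCC)CCCC.[Br-].BrBr | starting material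
8 | thelephenol, 2-bromo-6-(3,5-dibromo-4-hydroxybenzyl)-4-(hydroxymethyl)phenol | OCc1cc(Br)c(O)c(Cc2cc(Br)c(O)c(Br)c2)c1 | target

## Step count and risks

Total step count: 4. Longest linear sequence: 4 steps (from 1 or 2 to 8).

**Step 4 (key step).** The most likely failures are ipso substitution at C4 of ring A with loss of the one-carbon side chain, and fragmentation of the diarylmethane after ipso attack at C6 of ring A or C1 of ring B. Both are driven by local excess of electrophile. Peroxide may also be consumed unproductively by reduction of hypobromite to bromide with release of oxygen, which would leave under-brominated mixtures, and the peroxo complex may oxidise the benzylic alcohol once the bromide is used up.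
Fallback, setting out from 5 and returning to the route at 8: the bromination is moved ahead of the reduction, so that no hydroxymethyl group is present when the electrophile is used. Ester 5 is treated with Br2 (3 equiv) in AcOH at 15–20 °C. Ring B is brominated twice and the ester-deactivated ring A once at its only free ortho position, to give methyl 3-bromo-5-(3,5-dibromo-4-hydroxybenzyl)-4-hydroxybenzoate F1. F1 is then reduced with excess i-Bu2AlH in THF at −78→0 °C with a neutral tartrate work-up. This hydride leaves aryl bromides untouched and should give 8 directly.

**Step 3.** The reduction may stall, because the para phenoxide deactivates the ester and the aluminium phenoxides are poorly soluble. If it is then forced by heating, it may over-reduce through elimination of the benzylic aluminate to a quinone methide and hydride addition, which amounts to hydrogenolysis of the new C–O bond.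
Fallback, setting out from 5 and returning at 6: the phenoxide is removed from the problem. Both phenols of 5 are silylated (t-BuMe2SiCl, imidazole, DMF) to methyl 4-(tert-butyldimethylsilyloxy)-3-[4-(tert-butyldimethylsilyloxy)benzyl]benzoate F2. The ester is reduced with i-Bu2AlH in CH2Cl2 at −78 °C to {4-(tert-butyldimethylsilyloxy)-3-[4-(tert-butyldimethylsilyloxy)benzyl]phenyl}methanol F3. The aryl silyl ethers are then cleaved with Bu4NF buffered with AcOH in THF at 0 °C to give 6.

**Step 2.** The ester may be cleaved to the acid alongside the ethers, or demethylation may stop part-way because the ester carbonyl ties up Lewis acid.
Fallback, setting out from 4 and returning at 5: the Lewis acid is replaced by a soft nucleophile and full dealkylation is accepted. Excess NaSEt in DMF at 120–140 °C removes all three methyl groups by SN2 attack and gives, after acidification, 4-hydroxy-3-(4-hydroxybenzyl)benzoic acid F4. Fischer esterification (MeOH, catalytic H2SO4, reflux) then restores the methyl ester and gives 5.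

**Step 1.** Homocoupling of the benzylic zinc reagent may occur during insertion or on palladium, and oxidative addition into the aryl bromide beside the methoxy group may be slow, so that the zinc reagent is lost to protonation before it couples.
Fallback, setting out from 2 (with 1) and returning at 4: the polarity is reversed and zinc is avoided. Miyaura borylation of 2 (B2pin2, PdCl2(dppf), KOAc, dioxane, 85 °C) gives methyl 4-methoxy-3-(4,4,5,5-tetramethyl-1,3,2-dioxaborolan-2-yl)benzoate F5. Suzuki–Miyaura coupling of F5 with benzylic chloride 1 (Pd(OAc)2, SPhos, K3PO4, toluene with a little water, 80 °C) then gives 4.

## Further compounds

F1 | step 4 | methyl 3-bromo-5-(3,5-dibromo-4-hydroxybenzyl)-4-hydroxybenzoate | COC(=O)c1cc(Br)c(O)c(Cc2cc(Br)c(O)c(Br)c2)c1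
F2 | step 3 | methyl 4-(tert-butyldimethylsilyloxy)-3-[4-(tert-butyldimethylsilyloxy)benzyl]benzoate | COC(=O)c1ccc(O[Si](C)(C)C(C)(C)C)c(Cc2ccc(O[Si](C)(C)C(C)(C)C)cc2)c1
F3 | step 3 | {4-(tert-butyldimethylsilyloxy)-3-[4-(tert-butyldimethylsilyloxy)benzyl]phenyl}methanol | OCc1ccc(O[Si](C)(C)C(C)(C)C)c(Cc2ccc(O[Si](C)(C)C(C)(C)C)cc2)c1
F4 | step 2 | 4-hydroxy-3-(4-hydroxybenzyl)benzoic acid | OC(=O)c1ccc(O)c(Cc2ccc(O)cc2)c1
F5 | step 1 | methyl 4-methoxy-3-(4,4,5,5-tetramethyl-1,3,2-dioxaborolan-2-yl)benzoate | COC(=O)c1ccc(OC)c(c1)B1OC(C)(C)C(C)(C)O1
A1 | alternative 1 | methyl 3-bromo-5-(3,5-dibromo-4-methoxybenzoyl)-4-methoxybenzoate | COC(=O)c1cc(Br)c(OC)c(C(=O)c2cc(Br)c(OC)c(Br)c2)c1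
A2 | alternative 1 | methyl 3-bromo-5-iodo-4-methoxybenzoate | COC(=O)c1cc(Br)c(OC)c(I)c1
A3 | alternative 1 | (3,5-dibromo-4-methoxyphenyl)boronic acid | COc1c(Br)cc(cc1Br)B(O)O
A4 | alternative 1 | carbon monoxide | [C-]#[O+]
A5 | alternative 2 | tris(tert-butyldimethylsilyl) ether of thelephenol | CC(C)(C)[Si](C)(C)OCc1cc(Br)c(O[Si](C)(C)C(C)(C)C)c(Cc2cc(Br)c(O[Si](C)(C)C(C)(C)C)c(Br)c2)c1
A6 | alternative 2 | 3,5-dibromo-4H-pyran-4-one | O=c1c(Br)cocc1Br
A7 | alternative 2 | {2-[3-bromo-2-(tert-butyldimethylsilyloxy)-5-(tert-butyldimethylsilyloxymethyl)phenyl]ethyl}triphenylphosphonium bromide | CC(C)(C)[Si](C)(C)OCc1cc(Br)c(O[Si](C)(C)C(C)(C)C)c(CC[P+](c2ccccc2)(c2ccccc2)c2ccccc2)c1.[Br-]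
A8 | alternative 3 | methyl 3-(3,5-dibromo-4-methoxybenzoyl)-4-hydroxybenzoate | COC(=O)c1ccc(O)c(C(=O)c2cc(Br)c(OC)c(Br)c2)c1
A9 | alternative 3 | methyl 3-hydroxy-2-oxo-2H-pyran-6-carboxylate | COC(=O)c1ccc(O)c(=O)o1
A10 | alternative 3 | 1-(3,5-dibromo-4-methoxyphenyl)prop-2-yn-1-one | COc1c(Br)cc(cc1Br)C(=O)C#C
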